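**Assumptions:** (S)-2-(but-3-en-1-yl)oxirane is taken as purchasable in ≥98% ee (it is the hydrolytic-kinetic-resolution product of the cheap racemate). Carbons are numbered C1 (ester C=O) to C20 (CHBr). The target SMILES corresponds to the trans-2,5-disubstituted THF, (5R,8S).

## Retrosynthetic overview

1. Cut the C10–C11 sp–sp² bond: a chemoselective Sonogashira coupling (C–I over C–Br) joins a C1–C10 THF alkyne with a C11–C20 (1E,9E)-1-bromo-10-iodo-diene in the last step.
2. The diene comes from cyclooctene: a terminus-differentiating ozonolysis, then two Takai haloform olefinations (CHBr3, then CHI3) set both E-alkenes.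
3. The THF alkyne comes from a trans-THF-methanol by oxidation and Ohira–Bestmann homologation; the ester chain comes from an allyl group by cross-metathesis with methyl acrylate and hydrogenation.
4. The only ring (the THF) is formed early by a trans-selective Co-catalysed aerobic oxidative cyclisation of (S)-octa-1,7-dien-4-ol. C5 comes from the (S)-epoxide; C8 is set in the cyclisation.

## Route

### Fragment A (C1–C10)

**Step 1**
Reactants: 1, (S)-2-(but-3-en-1-yl)oxirane; 2, vinylmagnesium bromide
Product: 3, (S)-octa-1,7-dien-4-ol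
Conditions: 2 (1.5 equiv), CuI (10 mol%), THF, –40 → –20 °C; aq. NH4Cl
Reagents that add atoms: vinylmagnesium bromide (2), C=C[Mg]Br
Why: Cu-catalysed SN2 epoxide opening by the Grignard at the unhindered CH2; the C–O stereocentre is not touched and becomes C5.

**Step 2**
Reactants: 3, (S)-octa-1,7-dien-4-ol
Product: 4, [(2S,5S)-5-(prop-2-en-1-yl)oxolan-2-yl]methanol (trans)
Conditions: Co(nmp)2 (10 mol%), t-BuOOH (10 mol%), O2 (1 atm), i-PrOH, 55 °C
Reagents that add atoms: dioxygen, O=O
Why: Mukaiyama (Pagenkopf variant) aerobic oxidative cyclisation of a 4-pentenol is a hydroxyl-directed 5-exo closure that gives trans-2,5-THF-methanols (typically >95:5), so the carbinol centre sets C8 trans to it; the other alkene is homoallylic and cannot form a five-membered ring.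

**Step 3**
Reactants: 4, [(2S,5S)-5-allyloxolan-2-yl]methanol; 5, methyl acrylate
Product: 6, methyl (2E)-4-[(2S,5S)-5-(hydroxymethyl)oxolan-2-yl]but-2-enoate
Conditions: 5 (5 equiv), Hoveyda–Grubbs II (3 mol%), CH2Cl2, 40 °C
Reagents that add atoms: methyl acrylate (5), C=CC(=O)OC
Why: Olefin cross-metathesis of a terminal (type I) alkene with an acrylate (type II) gives the cross product selectively and tolerates the free primary alcohol; it completes the C1–C4 chain.

**Step 4**
Reactants: 6, methyl (2E)-4-[(2S,5S)-5-(hydroxymethyl)oxolan-2-yl]but-2-enoate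
Product: 7, methyl 4-[(2R,5S)-5-(hydroxymethyl)oxolan-2-yl]butanoate
Conditions: H2 (1 atm), 10% Pd/C, EtOAc, rt
Reagents that add atoms: none
Why: Catalytic hydrogenation of the enoate; nothing else is reducible. The descriptor at the chain-bearing carbon changes from S to R only because CIP priorities change.

**Step 5**
Reactants: 7, methyl 4-[(2R,5S)-5-(hydroxymethyl)oxolan-2-yl]butanoate
Product: 8, methyl 4-[(2R,5S)-5-formyloxolan-2-yl]butanoate
Conditions: Dess–Martin periodinane, NaHCO3, CH2Cl2, 0 °C → rt; use crude
Reagents that add atoms: none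
Why: Buffered Dess–Martin oxidation gives the α-alkoxy aldehyde without over-oxidation or epimerisation.

**Step 6**
Reactants: 8, methyl 4-[(2R,5S)-5-formyloxolan-2-yl]butanoate
Product: 9, methyl 4-[(2R,5S)-5-ethynyloxolan-2-yl]butanoate
Conditions: Bestmann–Ohira reagent, K2CO3, MeOH, 0 °C → rt
Reagents that add atoms: dimethyl (1-diazo-2-oxopropyl)phosphonate, COP(=O)(OC)C(=[N+]=[N-])C(C)=O
Why: Seyferth–Gilbert homologation (Ohira–Bestmann modification) converts the aldehyde into the terminal alkyne under mild carbonate conditions; transesterification of the methyl ester in MeOH is degenerate, and the short cold reaction preserves the C8 centre.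

### Fragment B (C11–C20)

**Step 7**
Reactants: 10, cyclooctene
Product: 11, 8,8-dimethoxyoctanal
Conditions: O3, CH2Cl2/MeOH, –78 °C; TsOH·H2O, rt; NaHCO3; Me2S
Reagents that add atoms: ozone, [O-][O+]=O; methanol, CO
Why: Schreiber terminus-differentiating ozonolysis: the aldehyde end is acetalised under acid while the methoxy-hydroperoxide end is reduced by Me2S to the free aldehyde.

**Step 8**
Reactants: 11, 8,8-dimethoxyoctanal
Product: 12, (E)-1-bromo-9,9-dimethoxynon-1-ene
Conditions: CrBr2 (from CrBr3, LiAlH4), CHBr3, THF, 50 °C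
Reagents that add atoms: bromoform, BrC(Br)Br
Why: Takai–Utimoto haloform olefination via a gem-dichromium species gives the E-vinyl bromide; CrBr2 avoids Br/Cl scrambling and the acetal is inert.

**Step 9**
Reactants: 12, (E)-1-bromo-9,9-dimethoxynon-1-ene
Product: 13, (E)-9-bromonon-8-enal
Conditions: 1 M aq. HCl, THF, rt
Reagents that add atoms: water, O
Why: Acid hydrolysis of the dimethyl acetal; the vinyl bromide is unaffected.

**Step 10**
Reactants: 13, (E)-9-bromonon-8-enal
Product: 14, (1E,9E)-1-bromo-10-iododeca-1,9-diene
Conditions: CrCl2 (6 equiv), CHI3 (2 equiv), dioxane/THF 6:1, 0 °C → rt, dark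
Reagents that add atoms: iodoform, IC(I)I
Why: Takai iodo-olefination gives the E-vinyl iodide (dioxane raises the E/Z ratio); the vinyl bromide does not react with Cr(II) in the absence of Ni.

### Fragment union

**Step 11**
Reactants: 9, methyl 4-[(2R,5S)-5-ethynyloxolan-2-yl]butanoate; 14, (1E,9E)-1-bromo-10-iododeca-1,9-diene (1.2 equiv)
Product: 15, Mutafuran C, methyl 4-[(2R,5S)-5-[(3E,11E)-12-bromododeca-3,11-dien-1-yn-1-yl]oxolan-2-yl]butanoate
Conditions: Pd(PPh3)4 (5 mol%), CuI (10 mol%), i-Pr2NH, degassed THF, 0 °C → rt
Reagents that add atoms: none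
Why: Sonogashira coupling; oxidative addition into the vinyl C–I bond is much faster than into C–Br at or below rt, so the bromide survives, alkene geometry is retained, and the mild amine base does not affect the ester or the propargylic C8 centre.

## Compound list

1 | (S)-2-(but-3-en-1-yl)oxirane | C=CCC[C@H]1CO1 | starting material
2 | vinylmagnesium bromide | C=C[Mg]Br | starting material
3 | (S)-octa-1,7-dien-4-ol | C=CC[C@@H](O)CCC=C | intermediate
4 | [(2S,5S)-5-(prop-2-en-1-yl)oxolan-2-yl]methanol | C=CC[C@@H]1CC[C@@H](CO)O1 | intermediate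
5 | methyl acrylate | C=CC(=O)OC | starting material
6 | methyl (2E)-4-[(2S,5S)-5-(hydroxymethyl)oxolan-2-yl]but-2-enoate | COC(=O)/C=C/C[C@@H]1CC[C@@H](CO)O1 | intermediate
7 | methyl 4-[(2R,5S)-5-(hydroxymethyl)oxolan-2-yl]butanoate | COC(=O)CCC[C@@H]1CC[C@@H](CO)O1 | intermediate
8 | methyl 4-[(2R,5S)-5-formyloxolan-2-yl]butanoate | COC(=O)CCC[C@@H]1CC[C@@H](C=O)O1 | intermediate
9 | methyl 4-[(2R,5S)-5-ethynyloxolan-2-yl]butanoate | COC(=O)CCC[C@@H]1CC[C@@H](C#C)O1 | intermediate
10 | cyclooctene | C1=CCCCCCC1 | starting material
11 | 8,8-dimethoxyoctanal | COC(OC)CCCCCCC=O | intermediate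
12 | (E)-1-bromo-9,9-dimethoxynon-1-ene | COC(OC)CCCCCC/C=C/Br | intermediate
13 | (E)-9-bromonon-8-enal | O=CCCCCCC/C=C/Br | intermediate
14 | (1E,9E)-1-bromo-10-iododeca-1,9-diene | Br/C=C/CCCCCC/C=C/I | intermediate
15 | Mutafuran C | COC(=O)CCC[C@@H]1CC[C@@H](C#C/C=C/CCCCCC/C=C/Br)O1 | target

## Summary

Total steps: 11 (fragment A 6, fragment B 4, coupling 1).
Longest linear sequence: 7 (steps 1–6, then 11).

Steps most likely to fail, each with a fallback:

1. **Step 11 (I versus Br selectivity in the Sonogashira coupling).** Fallback: take the bromide out of the Pd step. Make (E)-9-iodo-1,1-dimethoxynon-8-ene from 11 (Takai, CHI3) and couple it with 9. Then hydrolyse the acetal and install the E-vinyl bromide last by CHBr3/CrBr2 Takai olefination on the enyne aldehyde.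
2. **Step 2 (Co cyclisation with a second alkene present).** Fallback: open 1 with 2-(1,3-dioxolan-2-yl)ethylmagnesium bromide instead of 2, so the cyclisation substrate is a simple mono-alkenol. Carry the acetal through oxidation and alkynylation, then convert it to the methyl ester (hydrolysis, Pinnick oxidation, TMSCHN2); this replaces the metathesis/hydrogenation sequence.
3. **Step 8 (Takai bromo-olefination: E/Z ratio, CrBr2 preparation).** Fallback: homologate aldehyde 11 to the terminal alkyne (Ohira–Bestmann) and make the vinyl bromide by hydrozirconation (Cp2Zr(H)Cl) then NBS, which gives only the E isomer by syn addition. The same alkyne/hydrozirconation–I2 tactic can replace step 10.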